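Look at the stall first. You wanted a quick number, so here is the problem as it stands, and then mine beside your forecast.

| flask | Z | X | L | remark | time |
|---|---|---|---|---|---|
| Friday's | 20 mM | 22 mM | 20 µM | run made earlier |  |
| Wednesday's | 28 mM | 22 mM | 20 µM | run made earlier |  |
| Tuesday's | 44 mM | 22 mM | 20 µM | run made earlier |  |
| larch | 20 mM | 22.0 mM | 20 µM | a single well-mixed tank run continuously and read at steady state, 40 min in it on average |  |
| elm | 20 mM | 22.0 mM | 20 µM | a closed flask charged with all of it at once and left for 40 min | 40 min |
| maple | 20 mM (fed, over 32.0 min) | 22.0 mM | 20 µM | all but Z at the start; Z goes in evenly over 32.0 min, the run ends at 40 min | 40 min |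
| ash | 20 mM | 22.0 mM (fed, over 32.0 min) | 20 µM | all but X at the start; X goes in evenly over 32.0 min, the run ends at 40 min | 40 min |

| run | time / min | Q / % | Z / % |
|---|---|---|---|
| Friday's | 2.00 | 11.5 | 86.0 |
| Friday's | 3.00 | 16.9 | 83.5 |
| Friday's | 4.00 | 21.5 | 79.4 |
| Friday's | 6.00 | 24.5 | 77.1 |
| Friday's | 10.0 | 28.2 | 73.3 |
| Friday's | 15.0 | 28.6 | 70.5 |
| Friday's | 25.0 | 29.9 | 69.7 |
| Wednesday's | 1.50 | 11.2 | 89.4 |
| Wednesday's | 5.00 | 19.6 | 79.4 |
| Wednesday's | 10.0 | 21.2 | 75.2 |
| Wednesday's | 15.0 | 22.8 | 75.1 |
| Wednesday's | 20.0 | 26.0 | 73.7 |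
| Wednesday's | 25.0 | 26.0 | 76.4 |
| Wednesday's | 30.0 | 25.2 | 75.2 |
| Tuesday's | 5.00 | 16.7 | 84.9 |
| Tuesday's | 10.0 | 16.4 | 81.3 |
| Tuesday's | 15.0 | 18.4 | 83.0 |
| Tuesday's | 20.0 | 17.5 | 81.6 |
| Tuesday's | 25.0 | 19.5 | 80.3 |
| Tuesday's | 30.0 | 19.9 | 81.9 |

(readings scatter by 1 percentage point)

- the stated concentrations are those of everything mixed, before any reaction; amounts are the same in each set-up
- the feed brings no volume worth counting
- the earlier runs were made in a closed, stirred flask

1. the set-up with the highest amount of Q at the outlet or at the end, in percent of the Z put in ("none" if the first two lie within 2 percentage points) (larch / elm / maple / ash / none)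
2. amount of Q at the outlet or at the end, in percent of the Z put in, larch
3. amount of Q at the outlet or at the end, in percent of the Z put in, elm
4. amount of Q at the outlet or at the end, in percent of the Z put in, maple
5. amount of Q at the outlet or at the end, in percent of the Z put in, ash

In Friday's run Q levels off, its last reading being 29.9 % of the Z charged, which is 5.98 mM, while 69.7 % of Z stands unused. In Tuesday's run, with Z at 44 mM, the last reading of Q is 8.76 mM. Your forecast reads the stall as “catalyst dying quickly” and gives larch 23 %, elm 31 %, maple 20 % and ash 11 %, with elm best.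

My own reading differs: I take X to be lost by a side path while it makes Q, both first order in c_X. With c_Z held near its charge, c_X then falls as exp(−t/τ), and Q reaches, at any time, the fraction of its plateau that X has lost. Friday's reading at 4.00 min, set against its last one as the plateau, gives τ = 3.15 min, the mean time X lasts in Friday's flask, a pseudo-first-order lifetime and a reading with its scatter.

The rule that follows, with c_Z held as before, is that steadily fed X, once its level has steadied, stands at its supply rate times τ. In ash that is 2.17 mM, far below the charge of 22.0 mM that elm starts with. With both steps first order in my reckoning, this level cancels from the share of X going to Q, so I put ash, larch and elm together near Friday's last reading and answer none. Maple I put well below them, since τ is much shorter than its feed time. We part on ash.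

The flask gives ash best at 32.8 %, with elm at 28.9 %, larch at 28.8 % and maple at 6.67 %.

    X + L ⇌ J (K = 45.4 M⁻¹, k = 14000 M⁻¹ min⁻¹)
    Z + J ⇌ G (K = 103 M⁻¹, k = 11500 M⁻¹ min⁻¹)
    G → L + Q (k = 6220 min⁻¹)
    X → E (k = 0.233 min⁻¹)

Ash leads elm by 3.9 percentage points, with its X never above 2.12 mM, where supply times τ gave 2.17 mM. In larch, with 40 min in the tank on average, the same τ gives 1.61 mM of X, and the tank holds 1.57 mM.

The runs are calculated with made-up constants; scatter was added.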